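Assumption: carbons carry the germacrane numbers of the target (ring C1–C10, lactone C11–C13, C14 = methyl on C10, C15 = CH2O on C4), and a named chiral ligand means the enantiomer that gives the stated configuration.

## Retrosynthetic overview

1. The ten-membered ring is closed last at C3–C4 by an intramolecular Nozaki–Hiyama–Kishi coupling of a (Z)-vinyl iodide with a β-silyloxy aldehyde; O-acetylation and desilylation finish the target.
2. C7–C8 comes from a Barbier allylation of a (Z)-enal (fragment B) with a 3-(bromomethyl)butenolide (fragment A); the new C8 hydroxyl is then angeloylated.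
3. Key bond: the lactone C6–O bond, made by an enantioconvergent iridium-catalysed allylic esterification of a racemic dienyl carbonate with 2-(bromomethyl)acrylic acid. It sets C6, and C6 relays to C7 and C8.
4. Fragment B comes from an asymmetric alkynylation (C1) and syn-methylcupration of the ynoate ((Z)-C9=C10). Fragment A comes from acrolein and a silyl propargyl ether by hydroalumination–iodination ((Z)-C4=C5).
5. Ring order: butenolide first (ring-closing metathesis; it becomes the α-methylene-γ-lactone in the Barbier step), then the ten-membered carbocycle.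

## Route

Step 1
Reactants: 1 tert-butyldimethyl(prop-2-yn-1-yloxy)silane; 2 acrolein
Product: 4 rac-6-[(tert-butyldimethylsilyl)oxy]hex-1-en-4-yn-3-ol, via lithium acetylide 3 (not isolated)
Conditions: n-BuLi, THF, −78 °C; then 2, −78 °C; H2O
Reagents that add atoms: none
Why: 1,2-addition of a lithium acetylide to the enal (alkynylation) assembles C4–C7 and C15; the carbinol carbon (C6) is left racemic because step 4 sets it.

Step 2
Reactants: 4 rac-6-[(tert-butyldimethylsilyl)oxy]hex-1-en-4-yn-3-ol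
Product: 6 rac-(4Z)-6-[(tert-butyldimethylsilyl)oxy]-5-iodohexa-1,4-dien-3-ol, via cyclic sodium vinylalanate 5 (not isolated)
Conditions: NaAlH2(OCH2CH2OMe)2 (Red-Al), THF, 0 °C; then I2, −78 °C; aq. work-up
Reagents that add atoms: iodine, II
Why: hydroxyl-directed trans-hydroalumination of the propargylic alcohol places aluminium on the distal alkyne carbon cis to the carbinol carbon, and iodinolysis with retention gives the (Z)-vinyl iodide that fixes the ring-cis C4=C5 geometry.

Step 3
Reactants: 6 rac-(4Z)-6-[(tert-butyldimethylsilyl)oxy]-5-iodohexa-1,4-dien-3-ol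
Product: 7 rac-(4Z)-6-[(tert-butyldimethylsilyl)oxy]-5-iodohexa-1,4-dien-3-yl methyl carbonate
Conditions: ClCO2Me, pyridine, CH2Cl2, 0 °C
Reagents that add atoms: methyl chloroformate, COC(=O)Cl
Why: O-acylation to the methyl carbonate gives a leaving group that ionises irreversibly (loss of CO2 and methoxide) in step 4.

Step 4
Reactants: 7 rac-(4Z)-6-[(tert-butyldimethylsilyl)oxy]-5-iodohexa-1,4-dien-3-yl methyl carbonate; 8 2-(bromomethyl)prop-2-enoic acid
Product: 9 (3R,4Z)-6-[(tert-butyldimethylsilyl)oxy]-5-iodohexa-1,4-dien-3-yl 2-(bromomethyl)prop-2-enoate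
Conditions: [Ir(cod)Cl]2 (2.5 mol%), (R)-BINOL-derived phosphoramidite–olefin ligand (10 mol%), THF, 25 °C, 8 added over 4 h
Reagents that add atoms: none
Why: Proposed new method: the monovalent iridium–phosphoramidite complex ionises either enantiomer of 7 with loss of CO2 to (η3-allyl) complexes of trivalent iridium (C7′–C7–C6) that interconvert through the η1 form at the unsubstituted terminus faster than the weakly nucleophilic carboxylate (formed salt-free from 8 and the expelled methoxide) attacks, so ligand-controlled outer-sphere C–O bond formation at the alkenyl-substituted terminus converges on the (R)-ester and sets C6; the ester ionises far more slowly than the carbonate, and the 2-substituted allyl bromide of 8 is not a substrate for this catalyst; the closest known reaction types are iridium-catalysed enantioselective allylic esterification of linear allylic carbonates with carboxylates and iridium/phosphoramidite–olefin-catalysed enantioconvergent substitution of racemic branched allylic alcohols by O-nucleophiles.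

Step 5
Reactants: 9 (3R,4Z)-6-[(tert-butyldimethylsilyl)oxy]-5-iodohexa-1,4-dien-3-yl 2-(bromomethyl)prop-2-enoate
Product: 10 (5R)-3-(bromomethyl)-5-[(1Z)-3-[(tert-butyldimethylsilyl)oxy]-2-iodoprop-1-en-1-yl]furan-2(5H)-one (fragment A)
Conditions: second-generation Grubbs catalyst RuCl2(=CHPh)(H2IMes)(PCy3) (5 mol%), CH2Cl2 (5 mM), 40 °C
Reagents that add atoms: none
Why: ring-closing metathesis between the vinyl group and the acrylate gives the butenolide (first ring); the trisubstituted vinyl iodide is inert and C6 is untouched.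

Step 6
Reactants: 11 ethyl 3,3-diethoxypropanoate
Product: 12 3,3-diethoxypropanal
Conditions: i-Bu2AlH (1.05 equiv), CH2Cl2, −78 °C; aq. work-up
Reagents that add atoms: none
Why: partial reduction of the ester stops at the aldehyde because the tetrahedral aluminium hemiacetal is stable at −78 °C.

Step 7
Reactants: 12 3,3-diethoxypropanal; 13 methyl propiolate
Product: 14 methyl (4S)-6,6-diethoxy-4-hydroxyhex-2-ynoate
Conditions: (R,R)-ProPhenol (10 mol%), Me2Zn (3 equiv), Ph3PO (20 mol%), toluene, 0 °C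
Reagents that add atoms: none
Why: dinuclear zinc–ProPhenol-catalysed asymmetric alkynylation of the aldehyde sets C1 (S) under ligand control.

Step 8
Reactants: 14 methyl (4S)-6,6-diethoxy-4-hydroxyhex-2-ynoate
Product: 15 methyl (4S)-4-[(tert-butyldimethylsilyl)oxy]-6,6-diethoxyhex-2-ynoate
Conditions: TBSCl, imidazole, DMF, 25 °C
Reagents that add atoms: tert-butyldimethylsilyl chloride, CC(C)(C)[Si](C)(C)Cl
Why: silylation protects the C1 hydroxyl, which also prevents lactonisation after the next step.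

Step 9
Reactants: 15 methyl (4S)-4-[(tert-butyldimethylsilyl)oxy]-6,6-diethoxyhex-2-ynoate
Product: 16 methyl (2Z,4S)-4-[(tert-butyldimethylsilyl)oxy]-6,6-diethoxy-3-methylhex-2-enoate
Conditions: MeLi, CuI (gives Me2CuLi), THF, −78 °C; H2O at −78 °C
Reagents that add atoms: lithium dimethylcuprate, [Li+].C[Cu-]C
Why: syn-carbocupration (conjugate addition of the cuprate to the ynoate) with protonation at low temperature puts the methyl group (C14) on C10 and leaves the ester cis to C1, giving the (Z)-C9=C10 olefin.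

Step 10
Reactants: 16 methyl (2Z,4S)-4-[(tert-butyldimethylsilyl)oxy]-6,6-diethoxy-3-methylhex-2-enoate
Product: 17 (2Z,4S)-4-[(tert-butyldimethylsilyl)oxy]-6,6-diethoxy-3-methylhex-2-en-1-ol
Conditions: i-Bu2AlH (2.2 equiv), CH2Cl2, −78 °C; aq. work-up
Reagents that add atoms: none
Why: 1,2-reduction of the enoate by the aluminium hydride gives the allylic alcohol without touching the olefin geometry.

Step 11
Reactants: 17 (2Z,4S)-4-[(tert-butyldimethylsilyl)oxy]-6,6-diethoxy-3-methylhex-2-en-1-ol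
Product: 18 (2Z,4S)-4-[(tert-butyldimethylsilyl)oxy]-6,6-diethoxy-3-methylhex-2-enal (fragment B)
Conditions: MnO2, CH2Cl2, 25 °C
Reagents that add atoms: none
Why: neutral allylic oxidation with MnO2 gives the β,β-disubstituted (Z)-enal with retention of geometry.

Step 12
Reactants: 10 fragment A; 18 fragment B
Product: 19 (1S,6R,7S,8R,4Z,9Z)-1,15-bis[(tert-butyldimethylsilyl)oxy]-3,3-diethoxy-8-hydroxy-4-iodo-3,4-secogermacra-4,9,11(13)-trien-12,6-olide
Conditions: indium powder (In), THF/H2O (3:1), 25 °C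
Reagents that add atoms: none
Why: Barbier allylation in which the allylindium from the bromomethyl butenolide adds through its γ-carbon (C7) in a chair Zimmerman–Traxler transition state on the face anti to the C6 substituent, giving the trans-lactone (C7) and the anti carbinol (C8) while the exocyclic methylene forms by allylic transposition.

Step 13
Reactants: 19 Barbier adduct; 20 angelic acid ((2Z)-2-methylbut-2-enoic acid)
Product: 22 (1S,6R,7S,8R,4Z,9Z)-8-angeloyloxy-1,15-bis[(tert-butyldimethylsilyl)oxy]-3,3-diethoxy-4-iodo-3,4-secogermacra-4,9,11(13)-trien-12,6-olide, via angelic 2,4,6-trichlorobenzoic anhydride 21 (not isolated)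
Conditions: 20, 2,4,6-trichlorobenzoyl chloride, Et3N, toluene, 25 °C; then 19, 75 °C
Reagents that add atoms: none
Why: Yamaguchi-type mixed-anhydride esterification run without a nucleophilic catalyst transfers the (Z)-2-methylbut-2-enoyl group without isomerisation to the tiglate and with retention at C8.

Step 14
Reactants: 22 angelate acetal
Product: 23 (1S,6R,7S,8R,4Z,9Z)-8-angeloyloxy-1,15-bis[(tert-butyldimethylsilyl)oxy]-4-iodo-3-oxo-3,4-secogermacra-4,9,11(13)-trien-12,6-olide
Conditions: PPTS (cat.), acetone/H2O (10:1), 40 °C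
Reagents that add atoms: water, O
Why: mild acid-catalysed acetal hydrolysis unmasks the C3 aldehyde while silyl ethers, allylic esters and the vinyl iodide survive.

Step 15
Reactants: 23 iodo aldehyde
Product: 24 (1S,3S,6S,7S,8R,4Z,9Z)-8-angeloyloxy-1,15-bis[(tert-butyldimethylsilyl)oxy]-3-hydroxygermacra-4,9,11(13)-trien-12,6-olide
Conditions: CrCl2 (8 equiv), NiCl2 (2 mol%), DMSO (2 mM), 25 °C; H2O
Reagents that add atoms: none
Why: intramolecular Nozaki–Hiyama–Kishi coupling closes the ten-membered ring with retention of the vinyl iodide geometry (ring-cis C4=C5), and C3 is set 1,3-anti to the β-silyloxy group at C1 (polar Evans-type induction in the non-chelated addition).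

Step 16
Reactants: 24 macrocyclic alcohol
Product: 25 (1S,3S,6S,7S,8R,4Z,9Z)-3-acetoxy-8-angeloyloxy-1,15-bis[(tert-butyldimethylsilyl)oxy]germacra-4,9,11(13)-trien-12,6-olide
Conditions: Ac2O, DMAP (cat.), pyridine, CH2Cl2, 0 °C
Reagents that add atoms: acetic anhydride, CC(=O)OC(C)=O
Why: DMAP-catalysed O-acetylation of the only free hydroxyl proceeds with retention at C3.

Step 17
Reactants: 25 bis-silyl ether
Product: 26 (1S,3S,6S,7S,8R,4Z,9Z)-3-acetoxy-8-angeloyloxy-1,15-dihydroxygermacra-4,9,11(13)-trien-12,6-olide (target)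
Conditions: HF·pyridine, pyridine, THF, 0 to 25 °C
Reagents that add atoms: none
Why: fluoride-mediated desilylation under buffered acidic conditions frees the C1 and C15 hydroxyls without acyl migration or conjugate addition to the α-methylene lactone.

## Compound list

1 | tert-butyldimethyl(prop-2-yn-1-yloxy)silane | C#CCO[Si](C)(C)C(C)(C)C | starting material
2 | acrolein | C=CC=O | starting material
3 | lithium acetylide of 1 | [Li]C#CCO[Si](C)(C)C(C)(C)C | intermediate
4 | rac-6-[(tert-butyldimethylsilyl)oxy]hex-1-en-4-yn-3-ol | C=CC(O)C#CCO[Si](C)(C)C(C)(C)C | intermediate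
5 | cyclic sodium alkoxy(vinyl)bis(2-methoxyethoxy)aluminate of 4 (racemic) | C=CC1O[Al-](OCCOC)(OCCOC)C(CO[Si](C)(C)C(C)(C)C)=C1.[Na+] | intermediate
6 | rac-(4Z)-6-[(tert-butyldimethylsilyl)oxy]-5-iodohexa-1,4-dien-3-ol | C=CC(O)/C=C(\I)CO[Si](C)(C)C(C)(C)C | intermediate
7 | rac-(4Z)-6-[(tert-butyldimethylsilyl)oxy]-5-iodohexa-1,4-dien-3-yl methyl carbonate | C=CC(OC(=O)OC)/C=C(\I)CO[Si](C)(C)C(C)(C)C | intermediate
8 | 2-(bromomethyl)prop-2-enoic acid | C=C(CBr)C(=O)O | starting material
9 | (3R,4Z)-6-[(tert-butyldimethylsilyl)oxy]-5-iodohexa-1,4-dien-3-yl 2-(bromomethyl)prop-2-enoate | C=C(CBr)C(=O)O[C@H](C=C)/C=C(\I)CO[Si](C)(C)C(C)(C)C | intermediate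
10 | (5R)-3-(bromomethyl)-5-[(1Z)-3-[(tert-butyldimethylsilyl)oxy]-2-iodoprop-1-en-1-yl]furan-2(5H)-one | O=C1O[C@@H](/C=C(\I)CO[Si](C)(C)C(C)(C)C)C=C1CBr | intermediate
11 | ethyl 3,3-diethoxypropanoate | CCOC(=O)CC(OCC)OCC | starting material
12 | 3,3-diethoxypropanal | O=CCC(OCC)OCC | intermediate
13 | methyl propiolate | C#CC(=O)OC | starting material
14 | methyl (4S)-6,6-diethoxy-4-hydroxyhex-2-ynoate | COC(=O)C#C[C@@H](O)CC(OCC)OCC | intermediate
15 | methyl (4S)-4-[(tert-butyldimethylsilyl)oxy]-6,6-diethoxyhex-2-ynoate | COC(=O)C#C[C@@H](O[Si](C)(C)C(C)(C)C)CC(OCC)OCC | intermediate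
16 | methyl (2Z,4S)-4-[(tert-butyldimethylsilyl)oxy]-6,6-diethoxy-3-methylhex-2-enoate | COC(=O)/C=C(C)\[C@@H](O[Si](C)(C)C(C)(C)C)CC(OCC)OCC | intermediate
17 | (2Z,4S)-4-[(tert-butyldimethylsilyl)oxy]-6,6-diethoxy-3-methylhex-2-en-1-ol | OC/C=C(C)\[C@@H](O[Si](C)(C)C(C)(C)C)CC(OCC)OCC | intermediate
18 | (2Z,4S)-4-[(tert-butyldimethylsilyl)oxy]-6,6-diethoxy-3-methylhex-2-enal | O=C/C=C(C)\[C@@H](O[Si](C)(C)C(C)(C)C)CC(OCC)OCC | intermediate
19 | (1S,6R,7S,8R,4Z,9Z)-1,15-bis[(tert-butyldimethylsilyl)oxy]-3,3-diethoxy-8-hydroxy-4-iodo-3,4-secogermacra-4,9,11(13)-trien-12,6-olide | C=C1C(=O)O[C@@H](/C=C(\I)CO[Si](C)(C)C(C)(C)C)[C@@H]1[C@H](O)/C=C(C)\[C@@H](O[Si](C)(C)C(C)(C)C)CC(OCC)OCC | intermediate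
20 | angelic acid, (2Z)-2-methylbut-2-enoic acid | C/C=C(/C)C(=O)O | starting material
21 | (2Z)-2-methylbut-2-enoic 2,4,6-trichlorobenzoic anhydride | C/C=C(/C)C(=O)OC(=O)c1c(Cl)cc(Cl)cc1Cl | intermediate
22 | (1S,6R,7S,8R,4Z,9Z)-8-angeloyloxy-1,15-bis[(tert-butyldimethylsilyl)oxy]-3,3-diethoxy-4-iodo-3,4-secogermacra-4,9,11(13)-trien-12,6-olide | C=C1C(=O)O[C@@H](/C=C(\I)CO[Si](C)(C)C(C)(C)C)[C@@H]1[C@H](OC(=O)/C(C)=C\C)/C=C(C)\[C@@H](O[Si](C)(C)C(C)(C)C)CC(OCC)OCC | intermediate
23 | (1S,6R,7S,8R,4Z,9Z)-8-angeloyloxy-1,15-bis[(tert-butyldimethylsilyl)oxy]-4-iodo-3-oxo-3,4-secogermacra-4,9,11(13)-trien-12,6-olide | C=C1C(=O)O[C@@H](/C=C(\I)CO[Si](C)(C)C(C)(C)C)[C@@H]1[C@H](OC(=O)/C(C)=C\C)/C=C(C)\[C@@H](O[Si](C)(C)C(C)(C)C)CC=O | intermediate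
24 | (1S,3S,6S,7S,8R,4Z,9Z)-8-angeloyloxy-1,15-bis[(tert-butyldimethylsilyl)oxy]-3-hydroxygermacra-4,9,11(13)-trien-12,6-olide | C=C1C(=O)O[C@H]2/C=C(/CO[Si](C)(C)C(C)(C)C)[C@@H](O)C[C@H](O[Si](C)(C)C(C)(C)C)/C(C)=C\[C@@H](OC(=O)/C(C)=C\C)[C@H]12 | intermediate
25 | (1S,3S,6S,7S,8R,4Z,9Z)-3-acetoxy-8-angeloyloxy-1,15-bis[(tert-butyldimethylsilyl)oxy]germacra-4,9,11(13)-trien-12,6-olide | C=C1C(=O)O[C@H]2/C=C(/CO[Si](C)(C)C(C)(C)C)[C@@H](OC(C)=O)C[C@H](O[Si](C)(C)C(C)(C)C)/C(C)=C\[C@@H](OC(=O)/C(C)=C\C)[C@H]12 | intermediate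
26 | (1S,3S,6S,7S,8R,4Z,9Z)-3-acetoxy-8-angeloyloxy-1,15-dihydroxygermacra-4,9,11(13)-trien-12,6-olide | C=C1C(=O)O[C@H]2/C=C(/CO)[C@@H](OC(C)=O)C[C@H](O)/C(C)=C\[C@@H](OC(=O)/C(C)=C\C)[C@H]12 | target

## Step count and risks

Total step count: 17. Longest linear sequence: 12 steps (steps 6–11, then 12–17); the other branch is 11 steps (steps 1–5, then 12–17).

**Step 4 (the proposed new method).** The allyl-iridium diastereomers may not equilibrate fully (low ee), some linear dienyl ester may form, or the allylic bromide of 8 may interfere. The fallback uses known chemistry and sets out from 1 and 2. A zinc–ProPhenol-catalysed asymmetric alkynylation of acrolein with alkyne 1 (Me2Zn, toluene, 0 °C) gives (3R)-6-[(tert-butyldimethylsilyl)oxy]hex-1-en-4-yn-3-ol F1. The hydroalumination–iodination of step 2 (Red-Al, then I2) converts it into (3R,4Z)-6-[(tert-butyldimethylsilyl)oxy]-5-iodohexa-1,4-dien-3-ol F2. Carbodiimide esterification with acid 8 (DCC, 5 mol% DMAP, CH2Cl2, −20 °C) comes back to the route at 9. C6 is then set by asymmetric C–C bond formation and the ester is made with retention.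

**Step 15.** The ring closure may give mainly the C3 epimer, because the 1,3-induction competes with the conformational demands of the forming ring. The fallback sets out from 23. The same chromium-mediated closure is accepted as it comes, and the epimeric alcohol, (1S,3R,6S,7S,8R,4Z,9Z)-8-angeloyloxy-1,15-bis[(tert-butyldimethylsilyl)oxy]-3-hydroxygermacra-4,9,11(13)-trien-12,6-olide F3, is esterified with inversion by a Mitsunobu reaction with acetic acid (PPh3, DIAD, toluene, 0 °C). This comes back to the route at 25 and replaces step 16.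

**Step 12.** The hindered (Z)-enal may couple with the wrong relative configuration at C8 (syn instead of anti adduct). The fallback sets out from 10 and 18. The C8 epimer, (1S,6R,7S,8S,4Z,9Z)-1,15-bis[(tert-butyldimethylsilyl)oxy]-3,3-diethoxy-8-hydroxy-4-iodo-3,4-secogermacra-4,9,11(13)-trien-12,6-olide F4, is esterified with inversion by a Mitsunobu reaction with angelic acid 20 (PPh3, DIAD, toluene, 0 °C). This comes back to the route at 22 and replaces step 13.

Further compounds
F1 | step 4 | (3R)-6-[(tert-butyldimethylsilyl)oxy]hex-1-en-4-yn-3-ol | C=C[C@@H](O)C#CCO[Si](C)(C)C(C)(C)C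
F2 | step 4 | (3R,4Z)-6-[(tert-butyldimethylsilyl)oxy]-5-iodohexa-1,4-dien-3-ol | C=C[C@@H](O)/C=C(\I)CO[Si](C)(C)C(C)(C)C
F3 | step 15 | (1S,3R,6S,7S,8R,4Z,9Z)-8-angeloyloxy-1,15-bis[(tert-butyldimethylsilyl)oxy]-3-hydroxygermacra-4,9,11(13)-trien-12,6-olide | C=C1C(=O)O[C@H]2/C=C(/CO[Si](C)(C)C(C)(C)C)[C@H](O)C[C@H](O[Si](C)(C)C(C)(C)C)/C(C)=C\[C@@H](OC(=O)/C(C)=C\C)[C@H]12
F4 | step 12 | (1S,6R,7S,8S,4Z,9Z)-1,15-bis[(tert-butyldimethylsilyl)oxy]-3,3-diethoxy-8-hydroxy-4-iodo-3,4-secogermacra-4,9,11(13)-trien-12,6-olide | C=C1C(=O)O[C@@H](/C=C(\I)CO[Si](C)(C)C(C)(C)C)[C@@H]1[C@@H](O)/C=C(C)\[C@@H](O[Si](C)(C)C(C)(C)C)CC(OCC)OCC
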